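**Retrosynthetic overview**

1. Drimane-type numbering is used throughout: ring A = C1–C5 + C10 (C3 = ketone, methyls on C4 and C5), ring B = C5–C10 (methyls on C8 and C9), C11 = OCH2 on C9. The last disconnection is the C11–O aryl ether (Mitsunobu reaction with isofraxidin) on the finished trans-decalin.
2. Ring A is opened at C1–C2 (aldol condensation of a C3 methyl ketone with a C1 aldehyde, then hydrogenation). Ring B is then opened at C5–C6.
3. Enabling feature: the quaternary ring-fusion carbon C5 is β to the C3 ketone through C4 and adjoins the C10–H methine. With ring A still open, C5=C4(Me)–C3(=O)Me is an acyclic tetrasubstituted enone in which allylic 1,3-strain holds H-10 in the alkene plane. A primary C6 radical tethered through C9 (C–I and enone β-carbon are both electrophilic beforehand) can then add to C5 only on the C9 face, which gives Me-5 anti to H-10, the trans fusion, from either enone isomer. A closed ring A would tie C1 to C3 and is expected to favour the cis fusion.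
4. The C8/C9/C10 triad is set beforehand on a temporary five-membered ring (C11–O–C1–C10–C9) made from a menthyloxybutenolide: copper-catalysed Grignard addition (C10), methylation, iridium-catalysed crotylation (C9, C8). The ring is carried as a 2,5-dimethoxytetrahydrofuran (masked C1/C11 dialdehyde) and cleaved after the key step.
5. Ring order: temporary oxygen ring → ring B (C5–C6) → ring A (C1–C2); C4 is corrected at the end by equilibration.

Key step: step 10

Remark: (5S)-5-(d-menthyloxy)furan-2(5H)-one 1 is treated as a purchasable chiral building block (otherwise two steps from furfural and (+)-menthol); the acetal carbons of 8–17 are anomer mixtures of no consequence.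

**Route**

Step 1
Reactants: 1 (5S)-5-(d-menthyloxy)furan-2(5H)-one; 2 isopropenylmagnesium bromide
Product: 3 (4R,5S)-5-(d-menthyloxy)-4-(prop-1-en-2-yl)dihydrofuran-2(3H)-one
Conditions: CuBr·SMe2 (10 mol %), THF, −78 °C; aq. NH4Cl
Reagents that add atoms: none
Why: Copper-catalysed conjugate addition of the alkenyl Grignard reagent to the γ-alkoxybutenolide should occur anti to the menthyloxy group on the acetal carbon (C1), which sets C10 by substrate control.

Step 2
Reactants: 3 (4R,5S)-5-(d-menthyloxy)-4-(prop-1-en-2-yl)dihydrofuran-2(3H)-one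
Product: 4 (3S,4R,5S)-3-methyl-5-(d-menthyloxy)-4-(prop-1-en-2-yl)dihydrofuran-2(3H)-one
Conditions: LiN(i-Pr)2, THF, −78 °C; MeI, −78 → −30 °C
Reagents that add atoms: iodomethane, CI
Why: Lactone enolate alkylation anti to the neighbouring isopropenyl group installs the C9 methyl; the C9 configuration is provisional because this centre is re-formed in step 3.

Step 3
Reactants: 4 (3S,4R,5S)-3-methyl-5-(d-menthyloxy)-4-(prop-1-en-2-yl)dihydrofuran-2(3H)-one; 5 (E)-but-2-en-1-yl methyl carbonate
Product: 7 (3S,4S,5S)-3-[(2S)-but-3-en-2-yl]-3-methyl-5-(d-menthyloxy)-4-(prop-1-en-2-yl)dihydrofuran-2(3H)-one, via silyl ketene acetal 6 (not isolated)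
Conditions: LiN(i-Pr)2, Me3SiCl, THF, −78 °C; then [Ir(cod)Cl]2 (2 mol %), BINOL/bis(1-phenylethyl)amine phosphoramidite (4 mol %, antipode giving (S) at C8), CsF and ZnF2 (0.2 equiv each), THF, 40 °C
Reagents that add atoms: none
Why: Iridium-catalysed branched-selective allylic alkylation of a silyl ketene acetal: the allyl–iridium electrophile should attack C9 on the lactone face anti to the C10 isopropenyl group (quaternary C9, substrate control), while the phosphoramidite ligand fixes the methyl-bearing allylic carbon C8 (catalyst control).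

Step 4
Reactants: 7 (3S,4S,5S)-3-[(2S)-but-3-en-2-yl]-3-methyl-5-(d-menthyloxy)-4-(prop-1-en-2-yl)dihydrofuran-2(3H)-one
Product: 8 lactol of 7 (C11 anomer mixture)
Conditions: i-Bu2AlH (1.1 equiv), CH2Cl2, −78 °C; aq. KNaC4H4O6
Reagents that add atoms: none
Why: Half-reduction of the hindered lactone should stop at the lactol because the tetrahedral aluminium alkoxide persists at −78 °C; C11 becomes an acetal carbon of no stereochemical consequence.

Step 5
Reactants: 8 lactol of 7
Product: 9 3-[(2S)-but-3-en-2-yl]-2,5-dimethoxy-3-methyl-4-(prop-1-en-2-yl)tetrahydrofuran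
Conditions: MeOH, camphorsulfonic acid (5 mol %), 3 Å MS, rt
Reagents that add atoms: methanol, CO
Why: Acid-catalysed acetal exchange through the two cyclic oxocarbenium ions should convert the lactol and the menthyl acetal into the 2,5-dimethoxytetrahydrofuran (masked C1/C11 dialdehyde) and release the auxiliary.

Step 6
Reactants: 9 3-[(2S)-but-3-en-2-yl]-2,5-dimethoxy-3-methyl-4-(prop-1-en-2-yl)tetrahydrofuran
Product: 11 3-[(2S)-4-iodobutan-2-yl]-2,5-dimethoxy-3-methyl-4-(prop-1-en-2-yl)tetrahydrofuran, via alkylzirconocene chloride 10 (not isolated)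
Conditions: Cp2Zr(H)Cl (1.2 equiv), THF, rt; I2, 0 °C
Reagents that add atoms: iodine, II
Why: Hydrozirconation should place zirconium on the terminal carbon C6 of the monosubstituted vinyl group (the hindered 1,1-disubstituted isopropenyl group reacts much more slowly), and iodinolysis of the C–Zr bond gives the primary iodide.

Step 7
Reactants: 11 3-[(2S)-4-iodobutan-2-yl]-2,5-dimethoxy-3-methyl-4-(prop-1-en-2-yl)tetrahydrofuran
Product: 13 1-{4-[(2S)-4-iodobutan-2-yl]-2,5-dimethoxy-4-methyltetrahydrofuran-3-yl}ethan-1-one, via diol 12 (not isolated)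
Conditions: OsO4 (2 mol %), NaIO4 (4 equiv), 2,6-lutidine, dioxane/H2O 3:1, rt
Reagents that add atoms: osmium tetroxide, O=[Os](=O)(=O)=O; sodium periodate, [Na+].[O-]I(=O)(=O)=O
Why: Lemieux–Johnson cleavage of the only remaining alkene unmasks the C5 methyl ketone; the buffered medium should spare the acetals and C10, whose acetyl group already sits trans to the bulky C8 side chain on the five-membered ring.

Step 8
Reactants: 13 1-{4-[(2S)-4-iodobutan-2-yl]-2,5-dimethoxy-4-methyltetrahydrofuran-3-yl}ethan-1-one; 14 but-2-en-2-ylmagnesium bromide (E/Z mixture)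
Product: 15 2-{4-[(2S)-4-iodobutan-2-yl]-2,5-dimethoxy-4-methyltetrahydrofuran-3-yl}-3-methylpent-3-en-2-ol (carbinol epimers, E/Z)
Conditions: LaCl3·2LiCl (0.3 equiv), THF, −78 → −30 °C; aq. NH4Cl
Reagents that add atoms: none
Why: Lanthanum-assisted 1,2-addition of the alkenyl Grignard reagent should outrun enolisation of the hindered methyl ketone; the carbinol centre and the alkene geometry are erased in steps 9 and 10.

Step 9
Reactants: 15 tertiary allylic alcohol
Product: 16 4-{4-[(2S)-4-iodobutan-2-yl]-2,5-dimethoxy-4-methyltetrahydrofuran-3-yl}-3-methylpent-3-en-2-one (E/Z mixture)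
Conditions: pyridinium chlorochromate [C5H5NH][CrO3Cl] (2.5 equiv), NaOAc, 4 Å MS, CH2Cl2, rt
Reagents that add atoms: pyridinium chlorochromate, [O-][Cr](=O)(=O)Cl.c1cc[nH+]cc1
Why: Babler–Dauben oxidative transposition: the chromate ester of the tertiary allylic alcohol should undergo a [3,3] shift to the secondary allylic chromate, which is oxidised to the tetrasubstituted enone (both geometrical isomers are used).

Step 10
Reactants: 16 tetrasubstituted enone iodide (E/Z mixture)
Product: 17 3-(1,3-dimethoxy-4,7,7a-trimethyloctahydro-2-benzofuran-4-yl)butan-2-one (ring B closed; Me-5 anti to H-10; C4 epimer mixture)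
Conditions: Bu3SnH (1.3 equiv, syringe pump, 8 h), AIBN (0.2 equiv), benzene (0.005 M), 80 °C
Reagents that add atoms: none
Why: Iodine abstraction by the tin radical gives the primary C6 radical, which adds to C5, the β-carbon of the tetrasubstituted enone, and the resulting α-keto radical at C4 is reduced by Bu3SnH, so that two carbons that are both electrophilic in the precursor are joined; the closest known reaction type is the tin hydride mediated radical conjugate cyclisation of ω-iodoalkyl enones and enoates that builds quaternary centres. Ring B (C5–C10) is closed in the 6-exo-trig mode onto an acceptor alkene that stays outside the new ring. The quaternary centre C5 is controlled by allylic 1,3-strain about the C10–C5 bond: each enone isomer carries a substituent on C4 (methyl or acetyl) cis to C10, so H-10 lies in the alkene plane, C9 and C1 flank the two faces, and the radical tethered through C9 can reach C5 only on the C9 face, which places C4 and C1 trans-diequatorial on ring B and Me-5 anti to H-10 (the trans ring fusion once ring A is closed in step 11). C4 is formed without control and is equilibrated in step 12, so the E/Z mixture of 16 and both C4 epimers should converge on one compound. The step needs chemoselective C–I homolysis and cyclisation faster than hydrogen transfer to C6; the enone polarisation, high dilution and slow addition of Bu3SnH are meant to secure this, and the acetals, the ketone and the C8–C10 stereocentres are not touched.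

Step 11
Reactants: 17 ring B ketone bis-acetal
Product: 19 (1S,2S,4aR,8aS)-1,2,4a,5-tetramethyl-6-oxo-1,2,3,4,4a,5,6,8a-octahydronaphthalene-1-carbaldehyde (epimer mixture at the methyl-bearing carbon next to the ketone), via dialdehyde 18 (not isolated)
Conditions: 2 M aq. HCl/THF 1:3, 50 °C
Reagents that add atoms: water, O
Why: Acetal hydrolysis unmasks the C1 and C11 aldehydes, and acid-catalysed aldol condensation of the methyl ketone (C2) with the C1 aldehyde should close ring A in the 6-(enolendo)-exo-trig mode; the C11 aldehyde on quaternary C9 is non-enolisable and reachable only through a seven-membered ring.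

Step 12
Reactants: 19 enone aldehyde
Product: 21 (1S,2S,4aR,5S,8aS)-1,2,4a,5-tetramethyl-6-oxodecahydronaphthalene-1-carbaldehyde, via C4-epimeric keto aldehyde 20 (not isolated)
Conditions: H2 (1 atm), Pd/C (10 wt %), EtOAc, rt; filtration; NaOMe (0.2 equiv), MeOH, rt
Reagents that add atoms: none
Why: Hydrogenation of the conjugated C1=C2 bond creates no stereocentre, and methoxide equilibration through the C3 enolate should funnel both C4 epimers into the equatorial methyl (cis to Me-5), the thermodynamic arrangement of 4,5-dimethyl-3-ketones of this type.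

Step 13
Reactants: 21 keto aldehyde
Product: 22 (1S,4aS,5S,6S,8aR)-5-(hydroxymethyl)-1,5,6,8a-tetramethyloctahydronaphthalen-2(1H)-one
Conditions: NaBH4 (0.4 equiv), EtOH/CH2Cl2 1:1, −78 °C
Reagents that add atoms: none
Why: Borohydride at −78 °C should reduce the aldehyde much faster than the α-branched cyclohexanone, giving the C11 alcohol without touching C3.

Step 14
Reactants: 22 keto alcohol; 23 isofraxidin (7-hydroxy-6,8-dimethoxy-2H-chromen-2-one)
Product: 24 6,8-dimethoxy-7-{[(1S,2S,4aR,5S,8aS)-1,2,4a,5-tetramethyl-6-oxodecahydronaphthalen-1-yl]methoxy}-2H-chromen-2-one (target)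
Conditions: PBu3 (2 equiv), N,N,N′,N′-tetramethylazodicarboxamide (2 equiv), toluene, 80 °C
Reagents that add atoms: none
Why: Mitsunobu etherification: the acidic phenol of isofraxidin should displace the alkoxyphosphonium at the primary C11; no stereocentre is involved and the ketone and the coumarin lactone are inert.

**Compound list**

1 | (5S)-5-{[(1S,2R,5S)-5-methyl-2-(propan-2-yl)cyclohexyl]oxy}furan-2(5H)-one [(5S)-5-(d-menthyloxy)-2(5H)-furanone] | O=C1C=C[C@@H](O[C@H]2C[C@@H](C)CC[C@@H]2C(C)C)O1 | starting material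
2 | isopropenylmagnesium bromide (prop-1-en-2-ylmagnesium bromide) | CC(=C)[Mg]Br | starting material
3 | (4R,5S)-5-(d-menthyloxy)-4-(prop-1-en-2-yl)dihydrofuran-2(3H)-one (isopropenyl trans to menthyloxy) | O=C1C[C@H](C(C)=C)[C@@H](O[C@H]2C[C@@H](C)CC[C@@H]2C(C)C)O1 | intermediate
4 | (3S,4R,5S)-3-methyl-5-(d-menthyloxy)-4-(prop-1-en-2-yl)dihydrofuran-2(3H)-one (methyl trans to isopropenyl) | O=C1[C@@H](C)[C@H](C(C)=C)[C@@H](O[C@H]2C[C@@H](C)CC[C@@H]2C(C)C)O1 | intermediate
5 | (E)-but-2-en-1-yl methyl carbonate | C/C=C/COC(=O)OC | starting material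
6 | trimethylsilyl ketene acetal of 4: trimethyl{[3-methyl-5-(d-menthyloxy)-4-(prop-1-en-2-yl)-4,5-dihydrofuran-2-yl]oxy}silane (C10 and C1 as in 4) | C[Si](C)(C)OC1=C(C)[C@H](C(C)=C)[C@@H](O[C@H]2C[C@@H](C)CC[C@@H]2C(C)C)O1 | intermediate
7 | (3S,4S,5S)-3-[(2S)-but-3-en-2-yl]-3-methyl-5-(d-menthyloxy)-4-(prop-1-en-2-yl)dihydrofuran-2(3H)-one (butenyl trans, C9 methyl cis to isopropenyl) | O=C1[C@@](C)([C@@H](C)C=C)[C@H](C(C)=C)[C@@H](O[C@H]2C[C@@H](C)CC[C@@H]2C(C)C)O1 | intermediate
8 | lactol of 7: 3-[(2S)-but-3-en-2-yl]-3-methyl-5-(d-menthyloxy)-4-(prop-1-en-2-yl)tetrahydrofuran-2-ol (other centres as in 7, C11 anomers) | OC1[C@@](C)([C@@H](C)C=C)[C@H](C(C)=C)[C@@H](O[C@H]2C[C@@H](C)CC[C@@H]2C(C)C)O1 | intermediate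
9 | 3-[(2S)-but-3-en-2-yl]-2,5-dimethoxy-3-methyl-4-(prop-1-en-2-yl)tetrahydrofuran (C8, C9, C10 as in 7; acetal anomers) | COC1[C@@](C)([C@@H](C)C=C)[C@H](C(C)=C)C(OC)O1 | intermediate
10 | alkylzirconocene chloride of 9 (Cp2ZrCl on terminal C6) | COC1[C@@](C)([C@@H](C)CC[Zr](Cl)(C2C=CC=C2)C2C=CC=C2)[C@H](C(C)=C)C(OC)O1 | intermediate
11 | 3-[(2S)-4-iodobutan-2-yl]-2,5-dimethoxy-3-methyl-4-(prop-1-en-2-yl)tetrahydrofuran | COC1[C@@](C)([C@@H](C)CCI)[C@H](C(C)=C)C(OC)O1 | intermediate
12 | 2-{4-[(2S)-4-iodobutan-2-yl]-2,5-dimethoxy-4-methyltetrahydrofuran-3-yl}propane-1,2-diol | COC1[C@@](C)([C@@H](C)CCI)[C@H](C(C)(O)CO)C(OC)O1 | intermediate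
13 | 1-{4-[(2S)-4-iodobutan-2-yl]-2,5-dimethoxy-4-methyltetrahydrofuran-3-yl}ethan-1-one (acetyl trans to the C8 side chain) | COC1[C@@](C)([C@@H](C)CCI)[C@H](C(C)=O)C(OC)O1 | intermediate
14 | but-2-en-2-ylmagnesium bromide (E/Z mixture) | CC=C(C)[Mg]Br | starting material
15 | 2-{4-[(2S)-4-iodobutan-2-yl]-2,5-dimethoxy-4-methyltetrahydrofuran-3-yl}-3-methylpent-3-en-2-ol (carbinol epimers, E/Z) | COC1[C@@](C)([C@@H](C)CCI)[C@H](C(C)(O)C(C)=CC)C(OC)O1 | intermediate
16 | 4-{4-[(2S)-4-iodobutan-2-yl]-2,5-dimethoxy-4-methyltetrahydrofuran-3-yl}-3-methylpent-3-en-2-one (E/Z mixture) | COC1[C@@](C)([C@@H](C)CCI)[C@H](C(C)=C(C)C(C)=O)C(OC)O1 | intermediate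
17 | 3-(1,3-dimethoxy-4,7,7a-trimethyloctahydro-2-benzofuran-4-yl)butan-2-one (drimane C5 R, C8 S, C9 S, C10 S; C4 epimers) | COC1[C@@]2(C)[C@@H](C)CC[C@@](C)(C(C)C(C)=O)[C@@H]2C(OC)O1 | intermediate
18 | 1,3,6-trimethyl-3-(3-oxobutan-2-yl)cyclohexane-1,2-dicarbaldehyde (ring B stereocentres as in 17) | O=C[C@@]1(C)[C@@H](C)CC[C@@](C)(C(C)C(C)=O)[C@@H]1C=O | intermediate
19 | (1S,2S,4aR,8aS)-1,2,4a,5-tetramethyl-6-oxo-1,2,3,4,4a,5,6,8a-octahydronaphthalene-1-carbaldehyde (C5 of the naphthalene as epimer mixture) | O=C[C@]1(C)[C@H]2C=CC(=O)C(C)[C@]2(C)CC[C@@H]1C | intermediate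
20 | C4-epimeric mixture of 21 (1,2,4a,5-tetramethyl-6-oxodecahydronaphthalene-1-carbaldehyde) | O=C[C@]1(C)[C@H]2CCC(=O)C(C)[C@]2(C)CC[C@@H]1C | intermediate
21 | (1S,2S,4aR,5S,8aS)-1,2,4a,5-tetramethyl-6-oxodecahydronaphthalene-1-carbaldehyde | O=C[C@]1(C)[C@H]2CCC(=O)[C@@H](C)[C@]2(C)CC[C@@H]1C | intermediate
22 | (1S,4aS,5S,6S,8aR)-5-(hydroxymethyl)-1,5,6,8a-tetramethyloctahydronaphthalen-2(1H)-one | OC[C@]1(C)[C@H]2CCC(=O)[C@@H](C)[C@]2(C)CC[C@@H]1C | intermediate
23 | isofraxidin (7-hydroxy-6,8-dimethoxy-2H-chromen-2-one) | COc1cc2ccc(=O)oc2c(OC)c1O | starting material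
24 | 6,8-dimethoxy-7-{[(1S,2S,4aR,5S,8aS)-1,2,4a,5-tetramethyl-6-oxodecahydronaphthalen-1-yl]methoxy}-2H-chromen-2-one (drimane numbering 4S,5R,8S,9S,10S) | COc1cc2ccc(=O)oc2c(OC)c1OC[C@]1(C)[C@H]2CCC(=O)[C@@H](C)[C@]2(C)CC[C@@H]1C | target

**Step count and risks**

Total step count: 14. Longest linear sequence: 14 steps (1 → 24).

Steps most likely to fail:

- Step 10 (key step). Hydrogen transfer to the C6 radical (direct reduction by Bu3SnH, or a 1,5-shift from C10–H or the C11 acetal C–H) may outrun the slow 6-exo addition to the congested, twisted tetrasubstituted enone. The fallback sets out from ketone 13 and uses a smaller, more electrophilic acceptor. Addition of isopropenylmagnesium bromide 2 (LaCl3·2LiCl, THF, −78 °C) gives the tertiary allylic alcohol F1, and pyridinium chlorochromate transposes it to the tetrasubstituted enal F2. The same tin hydride cyclisation, under the same allylic-strain control, gives the ring B aldehyde F3; MeMgBr then gives the secondary alcohol F4, and Dess–Martin oxidation returns to the route at 17.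
- Step 3. Bond formation at the congested C9 of the tetrasubstituted ketene acetal may be sluggish, and catalyst control at C8 may be eroded by the neighbouring stereocentres. The fallback sets out from lactone 4: O-ethylation with Et3O·BF4 followed by sodium (E)-but-2-en-1-olate gives the mixed cyclic orthoester F5. Heating (xylene, 140 °C, cat. pivalic acid) eliminates ethanol to the O-crotyl ketene acetal, whose chair Claisen rearrangement (C9 methyl cis to the allyloxy oxygen, E-crotyl group, bond formation anti to isopropenyl) should deliver the same C8/C9 arrangement and come back at 7.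
- Step 14. Displacement at the neopentyl-type C11 alkoxyphosphonium by the 2,6-dimethoxy-flanked phenol may stall, so that the activated alcohol decomposes instead. The fallback sets out from isofraxidin 23, which is converted into the aryl triflate F6 (Tf2O, pyridine, CH2Cl2, 0 °C). F6 is joined to alcohol 22 by palladium-catalysed C–O coupling (Pd2(dba)3, t-BuBrettPhos, Cs2CO3, toluene, 90 °C); this forms the O–aryl bond at the arene, needs no substitution at C11, and comes back at 24.

Further compounds
F1 | step 10 | 2-{4-[(2S)-4-iodobutan-2-yl]-2,5-dimethoxy-4-methyltetrahydrofuran-3-yl}-3-methylbut-3-en-2-ol (carbinol epimers) | COC1[C@@](C)([C@@H](C)CCI)[C@H](C(C)(O)C(C)=C)C(OC)O1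
F2 | step 10 | 3-{4-[(2S)-4-iodobutan-2-yl]-2,5-dimethoxy-4-methyltetrahydrofuran-3-yl}-2-methylbut-2-enal (E/Z mixture) | COC1[C@@](C)([C@@H](C)CCI)[C@H](C(C)=C(C)C=O)C(OC)O1
F3 | step 10 | 2-(1,3-dimethoxy-4,7,7a-trimethyloctahydro-2-benzofuran-4-yl)propanal (ring B as in 17; C4 epimers) | COC1[C@@]2(C)[C@@H](C)CC[C@@](C)(C(C)C=O)[C@@H]2C(OC)O1
F4 | step 10 | 3-(1,3-dimethoxy-4,7,7a-trimethyloctahydro-2-benzofuran-4-yl)butan-2-ol (ring B as in 17; epimers at C3 and C4) | COC1[C@@]2(C)[C@@H](C)CC[C@@](C)(C(C)C(C)O)[C@@H]2C(OC)O1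
F5 | step 3 | 2-[(E)-but-2-en-1-yloxy]-2-ethoxy-3-methyl-5-(d-menthyloxy)-4-(prop-1-en-2-yl)tetrahydrofuran (C9, C10, C1 as in 4) | CCOC1(OC/C=C/C)[C@@H](C)[C@H](C(C)=C)[C@@H](O[C@H]2C[C@@H](C)CC[C@@H]2C(C)C)O1
F6 | step 14 | 6,8-dimethoxy-2-oxo-2H-chromen-7-yl trifluoromethanesulfonate | COc1cc2ccc(=O)oc2c(OC)c1OS(=O)(=O)C(F)(F)F
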